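**Plan**
1. Retrosynthesis: the two tiglate ester C–O bonds and the aldehyde oxidation level are removed first. The side-chain carbinol is then taken back to a methyl ketone and further to a nitrile, and the C=CH2 carbon is cut from a methyl ketone. Finally the dihydrofuran ring is opened at O1–C7a and C2–C3, giving 4-fluoro-3-formylbenzonitrile and hydroxyacetone.
2. Enabling feature: C7a of the benzene ring is ortho to C3a, which carries C3 at the aldehyde level, and para to C5, whose side-chain carbon is carried as a nitrile. O1–C2 is the ketol unit of hydroxyacetone. An aldol at C3 followed by SNAr at C7a therefore closes the furan ring in one flask.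
3. Forward order: the benzene ring is bought and the furan ring is made in step 1. The ketone is then methylenated, the nitrile becomes the acetyl group, the ketone is reduced, both hydroxyls are acylated, and the isopropenyl methyl is oxidized to the aldehyde.
4. Stereochemistry: C3 and C2 come from the L-proline anti aldol, which maps onto the 2,3-trans ring. The (R) carbinol comes from RuCl[(R,R)-TsDPEN](p-cymene) transfer hydrogenation. The (E) ester geometry is bought with tigloyl chloride.

Key step: step 1

Remark: the SMILES is read as the 2,3-trans (2R,3S) dihydrobenzofuran with an (R)-configured 1-acyloxyethyl group and two (E)-2-methylbut-2-enoate (tiglate) esters.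

**Step 1**
Reactants: 1 4-fluoro-3-formylbenzonitrile; 2 hydroxyacetone (1-hydroxypropan-2-one)
Product: 4 (2S,3S)-2-acetyl-3-hydroxy-2,3-dihydro-1-benzofuran-5-carbonitrile, via anti-aldol adduct 3 (not isolated)
Conditions: L-proline (30 mol %), 2 (5 equiv), DMSO, rt; then K2CO3, 0 °C → rt, same flask
Reagents that add atoms: none
Why: Proposed new method: L-proline and 2 form the (E)-hydroxy-enamine, whose hydroxylated carbon adds to the formyl group of 1 through the carboxylic-acid-bridged hydrogen-bonded transition state (C2–C3 bond, anti adduct 3), after which carbonate ionizes the ketol hydroxyl and this alkoxide adds to C7a and expels fluoride through a Meisenheimer complex stabilized by the para nitrile (O1–C7a bond). The closest known reaction types are the proline-catalysed anti-selective aldol of hydroxyacetone with aldehydes and the SNAr-terminated domino annulations of activated 2-fluorobenzaldehydes, and only their union in one flask on a base-sensitive ketol aldol is new. The furan ring closes by a 5-exo-trig addition–elimination at C7a, and the benzylic hydroxyl cannot compete because it would have to form a four-membered ring. C3 is set by the catalyst, which exposes one face of the aldehyde, and C2 by the (E) geometry of the enamine, so that the anti diol becomes the 2,3-trans ring; C2 stays enolizable and any cis isomer should drift to the trans isomer, which is expected to be the more stable one. The step needs enamine formation at the hydroxylated carbon, which the hydroxyl itself secures, and a ring closure that outruns retro-aldol cleavage and dehydration to the benzofuran, which the nitrile para to fluorine, the five-membered transition state and a mild base at low temperature should secure.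

**Step 2**
Reactants: 4 (2S,3S)-2-acetyl-3-hydroxy-2,3-dihydro-1-benzofuran-5-carbonitrile
Product: 5 (2R,3S)-3-hydroxy-2-(prop-1-en-2-yl)-2,3-dihydro-1-benzofuran-5-carbonitrile
Conditions: Zn, CH2Br2, TiCl4, THF (pre-formed reagent, excess); CH2Cl2, 0 °C → rt
Reagents that add atoms: dibromomethane, BrCBr
Why: Takai–Lombardo methylenation: the non-basic zinc–titanium methylene reagent converts the only ketone into the alkene without enolizing the acidic C2–H, so epimerization, retro-aldol cleavage and aromatizing elimination should be avoided while the free hydroxyl and the nitrile are tolerated; no stereocentre is formed (the C2 descriptor changes from S to R only through the new substituent priority).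

**Step 3**
Reactants: 5 (2R,3S)-3-hydroxy-2-(prop-1-en-2-yl)-2,3-dihydro-1-benzofuran-5-carbonitrile
Product: 7 1-[(2R,3S)-3-hydroxy-2-(prop-1-en-2-yl)-2,3-dihydro-1-benzofuran-5-yl]ethan-1-one, via ketimine 6 (not isolated)
Conditions: MeLi (3 equiv), THF, −78 → 0 °C; then 1 M aq. HCl, 0 °C
Reagents that add atoms: methyllithium, [Li]C; water, O
Why: Organolithium addition to a nitrile: after deprotonation of the hydroxyl, MeLi adds once to the aryl nitrile to give the N-lithio ketimine, which cannot take up a second equivalent and is hydrolysed by cold dilute acid to the methyl ketone; no stereocentre is formed or touched.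

**Step 4**
Reactants: 7 1-[(2R,3S)-3-hydroxy-2-(prop-1-en-2-yl)-2,3-dihydro-1-benzofuran-5-yl]ethan-1-one
Product: 8 (2R,3S)-5-[(1R)-1-hydroxyethyl]-2-(prop-1-en-2-yl)-2,3-dihydro-1-benzofuran-3-ol
Conditions: RuCl[(R,R)-TsDPEN](p-cymene) (1 mol %), HCO2H/Et3N (5:2), CH2Cl2, rt → 40 °C
Reagents that add atoms: none
Why: Noyori asymmetric transfer hydrogenation: the (R,R)-TsDPEN ruthenium hydride should deliver hydride to the Si face of the aryl methyl ketone through the six-membered metal–ligand bifunctional transition state, setting the (R) carbinol by catalyst control (the (S,S) catalyst is known to give (S)-1-arylethanols), and it leaves the isolated alkene and the free hydroxyl untouched.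

**Step 5**
Reactants: 8 (2R,3S)-5-[(1R)-1-hydroxyethyl]-2-(prop-1-en-2-yl)-2,3-dihydro-1-benzofuran-3-ol; 9 tigloyl chloride ((2E)-2-methylbut-2-enoyl chloride, 3 equiv)
Product: 10 (1R)-1-[(2R,3S)-3-{[(2E)-2-methylbut-2-enoyl]oxy}-2-(prop-1-en-2-yl)-2,3-dihydro-1-benzofuran-5-yl]ethyl (2E)-2-methylbut-2-enoate
Conditions: pyridine, DMAP (cat.), CH2Cl2, 0 °C → rt
Reagents that add atoms: none
Why: DMAP-catalysed acylation (nucleophilic acyl substitution) of both secondary hydroxyls; the C–O bonds at the stereocentres are not broken, so configuration is retained, and the (E) geometry of the acyl unit should survive these non-isomerizing conditions.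

**Step 6**
Reactants: 10 (1R)-1-[(2R,3S)-3-{[(2E)-2-methylbut-2-enoyl]oxy}-2-(prop-1-en-2-yl)-2,3-dihydro-1-benzofuran-5-yl]ethyl (2E)-2-methylbut-2-enoate
Product: 11 (1R)-1-[(2R,3S)-2-(3-hydroxyprop-1-en-2-yl)-3-{[(2E)-2-methylbut-2-enoyl]oxy}-2,3-dihydro-1-benzofuran-5-yl]ethyl (2E)-2-methylbut-2-enoate
Conditions: SeO2 (cat.), tBuOOH, CH2Cl2, rt
Reagents that add atoms: tert-butyl hydroperoxide, CC(C)(C)OO (net oxygen donor); selenium dioxide, O=[Se]=O (oxygen carrier)
Why: Riley-type allylic oxidation (ene reaction with SeO2, then [2,3]-sigmatropic shift, with the selenium reoxidized by tBuOOH): it should attack the methyl group of the only electron-rich 1,1-disubstituted alkene, the conjugated tiglate alkenes being deactivated, as is known for 2-isopropenyl-2,3-dihydrobenzofurans; no stereocentre is formed, and any aldehyde 12 formed alongside is carried on.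

**Step 7**
Reactants: 11 (1R)-1-[(2R,3S)-2-(3-hydroxyprop-1-en-2-yl)-3-{[(2E)-2-methylbut-2-enoyl]oxy}-2,3-dihydro-1-benzofuran-5-yl]ethyl (2E)-2-methylbut-2-enoate
Product: 12 (1R)-1-[(2R,3S)-3-{[(2E)-2-methylbut-2-enoyl]oxy}-2-(3-oxoprop-1-en-2-yl)-2,3-dihydro-1-benzofuran-5-yl]ethyl (2E)-2-methylbut-2-enoate
Conditions: MnO2 (activated, excess), CH2Cl2, rt
Reagents that add atoms: none
Why: MnO2 oxidation of a primary allylic alcohol to the enal; the alcohol is the only free hydroxyl, and the neutral heterogeneous oxidant should leave the esters, the benzylic C–O bonds and the three stereocentres untouched.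

**Compound list**
1 | 4-fluoro-3-formylbenzonitrile | N#Cc1ccc(F)c(C=O)c1 | starting material
2 | hydroxyacetone (1-hydroxypropan-2-one) | CC(=O)CO | starting material
3 | 4-fluoro-3-[(1S,2S)-1,2-dihydroxy-3-oxobutyl]benzonitrile (anti-aldol adduct) | CC(=O)[C@@H](O)[C@@H](O)c1cc(C#N)ccc1F | intermediate
4 | (2S,3S)-2-acetyl-3-hydroxy-2,3-dihydro-1-benzofuran-5-carbonitrile | CC(=O)[C@H]1Oc2ccc(C#N)cc2[C@@H]1O | intermediate
5 | (2R,3S)-3-hydroxy-2-(prop-1-en-2-yl)-2,3-dihydro-1-benzofuran-5-carbonitrile | CC(=C)[C@H]1Oc2ccc(C#N)cc2[C@@H]1O | intermediate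
6 | (2R,3S)-5-ethanimidoyl-2-(prop-1-en-2-yl)-2,3-dihydro-1-benzofuran-3-ol (ketimine, formed as its N-lithio salt) | CC(=C)[C@H]1Oc2ccc(C(C)=N)cc2[C@@H]1O | intermediate
7 | 1-[(2R,3S)-3-hydroxy-2-(prop-1-en-2-yl)-2,3-dihydro-1-benzofuran-5-yl]ethan-1-one | CC(=C)[C@H]1Oc2ccc(C(C)=O)cc2[C@@H]1O | intermediate
8 | (2R,3S)-5-[(1R)-1-hydroxyethyl]-2-(prop-1-en-2-yl)-2,3-dihydro-1-benzofuran-3-ol | CC(=C)[C@H]1Oc2ccc([C@@H](C)O)cc2[C@@H]1O | intermediate
9 | tigloyl chloride, (2E)-2-methylbut-2-enoyl chloride | C/C=C(\C)C(Cl)=O | starting material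
10 | (1R)-1-[(2R,3S)-3-{[(2E)-2-methylbut-2-enoyl]oxy}-2-(prop-1-en-2-yl)-2,3-dihydro-1-benzofuran-5-yl]ethyl (2E)-2-methylbut-2-enoate | CC(=C)[C@H]1Oc2ccc([C@@H](C)OC(=O)/C(C)=C/C)cc2[C@@H]1OC(=O)/C(C)=C/C | intermediate
11 | (1R)-1-[(2R,3S)-2-(3-hydroxyprop-1-en-2-yl)-3-{[(2E)-2-methylbut-2-enoyl]oxy}-2,3-dihydro-1-benzofuran-5-yl]ethyl (2E)-2-methylbut-2-enoate | C=C(CO)[C@H]1Oc2ccc([C@@H](C)OC(=O)/C(C)=C/C)cc2[C@@H]1OC(=O)/C(C)=C/C | intermediate
12 | (1R)-1-[(2R,3S)-3-{[(2E)-2-methylbut-2-enoyl]oxy}-2-(3-oxoprop-1-en-2-yl)-2,3-dihydro-1-benzofuran-5-yl]ethyl (2E)-2-methylbut-2-enoate | C=C(C=O)[C@H]1Oc2ccc([C@@H](C)OC(=O)/C(C)=C/C)cc2[C@@H]1OC(=O)/C(C)=C/C | target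

Total step count: 7. Longest linear sequence: 7 steps (1 → 12).

**Steps most likely to fail**

Step 1. The carbonate stage may cleave the ketol aldol by retro-aldol reaction, which would erode the enantiomeric purity, or may drive loss of water to the aromatic 2-acetylbenzofuran. The electron-poor aldehyde may also give low anti selectivity, and proline may be consumed by N-arylation on the activated fluoroarene. The fallback uses known chemistry and separates the two bond formations with the olefination placed between them. It sets out from 1 and 2: the proline aldol is stopped and adduct 3 is isolated. Its ketone is methylenated with Zn, CH2Br2 and TiCl4 to 4-fluoro-3-[(1S,2R)-1,2-dihydroxy-3-methylbut-3-en-1-yl]benzonitrile F1, which has no carbonyl group and so cannot undergo retro-aldol cleavage, C2 epimerization or enolate-driven dehydration. Ring closure by intramolecular SNAr with NaH in THF/DMF at 0 °C → rt, where only the allylic alkoxide can reach C7a through a five-membered transition state, comes back to the route at compound 5; compound 4 and step 2 are bypassed.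

Step 6. The ene reaction may take the C2–H instead of the methyl hydrogen, oxidation may run on past the alcohol unevenly, and the acidic selenium species may ionize the benzylic esters. The fallback sets out from 10 and replaces the selenium chemistry by a chlorination and oxidation sequence. Ene-type allylic chlorination with Ca(OCl)2 and CO2 in CH2Cl2/H2O at 0 °C should give (1R)-1-[(2R,3S)-2-(3-chloroprop-1-en-2-yl)-3-{[(2E)-2-methylbut-2-enoyl]oxy}-2,3-dihydro-1-benzofuran-5-yl]ethyl (2E)-2-methylbut-2-enoate F2. A Kornblum-type oxidation of this allylic chloride with N-methylmorpholine N-oxide in MeCN at rt comes back to the route at compound 12; compound 11 and step 7 are bypassed.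

Step 2. The Lewis-acidic reagent may promote dehydration or retro-aldol cleavage of the free β-hydroxy ketone, or may be quenched by the hydroxyl so that conversion stalls. The fallback sets out from 4 and masks the hydroxyl before a neutral, thermal titanium carbene olefination. Silylation with TBSOTf and 2,6-lutidine in CH2Cl2 at −78 °C gives (2S,3S)-2-acetyl-3-[(tert-butyldimethylsilyl)oxy]-2,3-dihydro-1-benzofuran-5-carbonitrile F3. Petasis olefination with Cp2TiMe2 in toluene at 65 °C gives (2R,3S)-3-[(tert-butyldimethylsilyl)oxy]-2-(prop-1-en-2-yl)-2,3-dihydro-1-benzofuran-5-carbonitrile F4. Desilylation with TBAF in THF at 0 °C comes back to the route at compound 5.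

**Further compounds**
F1 | step 1 | 4-fluoro-3-[(1S,2R)-1,2-dihydroxy-3-methylbut-3-en-1-yl]benzonitrile | CC(=C)[C@@H](O)[C@@H](O)c1cc(C#N)ccc1F
F2 | step 6 | (1R)-1-[(2R,3S)-2-(3-chloroprop-1-en-2-yl)-3-{[(2E)-2-methylbut-2-enoyl]oxy}-2,3-dihydro-1-benzofuran-5-yl]ethyl (2E)-2-methylbut-2-enoate | C=C(CCl)[C@H]1Oc2ccc([C@@H](C)OC(=O)/C(C)=C/C)cc2[C@@H]1OC(=O)/C(C)=C/C
F3 | step 2 | (2S,3S)-2-acetyl-3-[(tert-butyldimethylsilyl)oxy]-2,3-dihydro-1-benzofuran-5-carbonitrile | CC(=O)[C@H]1Oc2ccc(C#N)cc2[C@@H]1O[Si](C)(C)C(C)(C)C
F4 | step 2 | (2R,3S)-3-[(tert-butyldimethylsilyl)oxy]-2-(prop-1-en-2-yl)-2,3-dihydro-1-benzofuran-5-carbonitrile | CC(=C)[C@H]1Oc2ccc(C#N)cc2[C@@H]1O[Si](C)(C)C(C)(C)C
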